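**Retrosynthetic overview**
1. Target ⇐ 2,9-bis-acetylation and hydroxyl-directed 3,4-epoxidation of a (3Z)-cyclodecadiene, which is closed last by ring-closing metathesis (C3=C4).
2. Metathesis precursor ⇐ γ-lactone by intramolecular Reformatsky addition to the C8 ketone; the C6-Cl/C7-O pair comes from chloride opening of a trans-6,7-epoxy ketone.
3. Epoxy ketone ⇐ E-enone made by the key intermolecular aldol (C6–C7 bond) between a ring-A methyl ketone (C1–C3, C7–C15, C20) and 2-bromoacrolein (C5, C6, C16), then Stille vinylation (C4).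
4. Methyl ketone ⇐ enantioselective Diels–Alder adduct (C1, C10), Felkin vinylation (C2), ynone transfer hydrogenation (C9), C11 methylation/hydroxylation.
5. Ring order: cyclohexene (Diels–Alder) → γ-lactone (Reformatsky) → ten-membered ring (metathesis) → epoxide.

Locants C1–C20 are those of the briarane skeleton of the target: C1 (quaternary, CH3-15), C2 (OAc), C3/C4 (epoxide), C5 (=C16H2), C6 (Cl), C7 (lactone O), C8 (tertiary OH), C9 (OAc), C10, C11 (OH, CH3-20), C12 (C=O), C13=C14, C17 (CH3-18), C19 (lactone C=O). TES = triethylsilyl, TIPS = triisopropylsilyl.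
Assumption: the sense of induction in the three catalytic asymmetric steps (2, 7, 19) is taken from the published models for the closest substrates; each catalyst is available in both mirror-image forms.

**Route**

Step 1
Reactants: 1 but-3-en-2-one
Product: 2 2-(triisopropylsilyloxy)buta-1,3-diene
Conditions: i-Pr3SiOTf, Et3N, Et2O, 0 °C → rt
Reagents that add atoms: triisopropylsilyl triflate, CC(C)[Si](OS(=O)(=O)C(F)(F)F)(C(C)C)C(C)C
Why: Soft enolisation and O-silylation (silyl enol ether formation) give the 2-siloxy diene; no stereocentre is formed.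

Step 2
Reactants: 2 2-(triisopropylsilyloxy)buta-1,3-diene; 3 ethyl (E)-3-methyl-4-oxobut-2-enoate
Product: 4 ethyl (1S,6S)-6-formyl-6-methyl-3-(triisopropylsilyloxy)cyclohex-3-ene-1-carboxylate
Conditions: (R)-o-tolyl-CBS oxazaborolidine (20 mol%), Tf2NH (18 mol%), CH2Cl2, −78 → −40 °C
Reagents that add atoms: none
Why: Corey oxazaborolidinium-catalysed Diels–Alder reaction: the catalyst binds the formyl group, so the CH2 terminus next to the siloxy carbon bonds to C10 (siloxy carbon para to C1), the E dienophile fixes C2 and C9 trans, and shielding of one enal face sets C1 and C10 absolutely.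

Step 3
Reactants: 4 Diels–Alder adduct
Product: 5 ethyl (1S,6S)-6-[(1S)-1-hydroxyprop-2-enyl]-6-methyl-3-(triisopropylsilyloxy)cyclohex-3-ene-1-carboxylate
Conditions: CH2=CHMgBr, THF, −78 °C; aq. NH4Cl
Reagents that add atoms: vinylmagnesium bromide, C=C[Mg]Br
Why: Grignard addition, chemoselective for the aldehyde at −78 °C; Felkin–Anh attack anti to the C1–C10 bond and past the C1 methyl sets C2 (minor epimer removed by chromatography).

Step 4
Reactants: 5 C2 allylic alcohol
Product: 6 2-O-TES ether of 5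
Conditions: Et3SiCl, imidazole, DMAP (cat.), DMF, 0 °C → rt
Reagents that add atoms: chlorotriethylsilane, CC[Si](Cl)(CC)CC
Why: Standard silylation, carried out at once so that the hydroxy ester cannot lactonise; no stereocentre is touched.

Step 5
Reactants: 6 2-O-TES ester
Product: 7 C9 Weinreb amide (N-methoxy-N-methyl carboxamide)
Conditions: MeNH(OMe)·HCl, i-PrMgCl, THF, −20 → 0 °C
Reagents that add atoms: N,O-dimethylhydroxylamine hydrochloride, CNOC.Cl
Why: Weinreb aminolysis of the ester by the magnesium amide; C10 keeps its trans relation to the C1 side chain.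

Step 6
Reactants: 7 Weinreb amide
Product: 8 C9 ynone (C9 ketone bearing C≡C–SiMe3)
Conditions: LiC≡CSiMe3, THF, −78 → 0 °C; aq. NH4Cl
Reagents that add atoms: lithium (trimethylsilyl)acetylide, [Li]C#C[Si](C)(C)C
Why: Acyl substitution on a Weinreb amide; the chelated tetrahedral intermediate prevents over-addition.

Step 7
Reactants: 8 ynone
Product: 9 (9S)-propargylic alcohol
Conditions: Ru[(S,S)-TsDPEN](p-cymene) (3 mol%), i-PrOH, rt
Reagents that add atoms: none
Why: Noyori asymmetric transfer hydrogenation: the alkyne is the π-directing group and the (S,S) catalyst gives the 9S carbinol, reinforced by Felkin–Anh hydride delivery anti to quaternary C1.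

Step 8
Reactants: 9 propargylic alcohol
Product: 10 2,9-bis-O-TES ether
Conditions: Et3SiOTf, 2,6-lutidine, CH2Cl2, −78 → 0 °C
Reagents that add atoms: triethylsilyl triflate, CC[Si](CC)(CC)OS(=O)(=O)C(F)(F)F
Why: Silyl triflate silylation of a hindered secondary alcohol; the TIPS enol ether is inert.

Step 9
Reactants: 10 bis-TES silyl enol ether
Product: 11 cyclohexenone (C12 ketone, C13=C14)
Conditions: Pd(OAc)2 (1.1 equiv), MeCN, 40 °C
Reagents that add atoms: none
Why: Saegusa–Ito oxidation; the enol ether regiochemistry fixed in step 2 places the new double bond at C13=C14 only.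

Step 10
Reactants: 11 enone
Product: 12 11-methyl enone (C11 epimers, major shown)
Conditions: LiN(i-Pr)2, THF, −78 °C; MeI, −78 → −30 °C
Reagents that add atoms: iodomethane, CI
Why: Kinetic enolate alkylation; C11 is the only enolisable position of the 4,4-disubstituted enone, and its configuration is erased in step 11.

Step 11
Reactants: 12 11-methyl enone
Product: 13 11-hydroxy-11-methyl enone (C11 as in target)
Conditions: KN(SiMe3)2, THF, −78 °C; 3-phenyl-2-(phenylsulfonyl)oxaziridine; aq. NH4Cl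
Reagents that add atoms: 3-phenyl-2-(phenylsulfonyl)oxaziridine, O=S(=O)(c1ccccc1)N1OC1c1ccccc1
Why: Davis enolate hydroxylation; the oxaziridine attacks the planar C11 enolate anti to the bulky vicinal C10 side chain, placing OH trans to C9 and CH3-20 cis to it.

Step 12
Reactants: 13 α-hydroxy enone
Product: 14 terminal alkyne
Conditions: K2CO3 (0.3 equiv), MeOH, 0 °C → rt
Reagents that add atoms: none
Why: Base-catalysed protodesilylation of the alkynylsilane; the hindered TES ethers survive.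

Step 13
Reactants: 14 terminal alkyne
Product: 15 2,9,11-tris-O-TES terminal alkyne
Conditions: Et3SiOTf, 2,6-lutidine, CH2Cl2, −78 → 0 °C
Reagents that add atoms: triethylsilyl triflate, CC[Si](CC)(CC)OS(=O)(=O)C(F)(F)F
Why: Silylation of the tertiary α-ketol hydroxyl blocks alkoxide formation and acyloin rearrangement in the base steps that follow.

Step 14
Reactants: 15 tris-TES alkyne
Product: 16 methyl ketone (C8 acetyl, C7 = CH3)
Conditions: Ph3PAuNTf2 (5 mol%), H2O, 1,4-dioxane, 40 °C
Reagents that add atoms: water, O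
Why: Gold-catalysed Markovnikov hydration of the terminal alkyne; C9 is untouched.

Step 15
Reactants: 17 acrolein
Product: 19 2-bromoacrolein, via 2,3-dibromopropanal 18 (not isolated)
Conditions: Br2, CH2Cl2, −78 °C; then Et3N, −78 → 0 °C
Reagents that add atoms: bromine, BrBr
Why: Bromine addition followed by E2 dehydrobromination of the α-bromo aldehyde.

Step 16
Reactants: 16 methyl ketone; 19 2-bromoacrolein
Product: 20 aldol adduct (6-hydroxy-8-ketone, C6 epimers)
Conditions: LiN(i-Pr)2, THF, −78 °C; then 19, −78 °C; aq. NH4Cl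
Reagents that add atoms: none
Why: Crossed aldol addition joining the two fragments at C6–C7: the kinetic lithium enolate forms only at the methyl group (the ring ketone has no α-hydrogen, C9–H is hindered) and adds 1,2 to the enal; the C6 carbinol centre is removed in step 17.

Step 17
Reactants: 20 aldol adduct
Product: 22 (6E)-5-bromo dienone, via C6 mesylate 21 (not isolated)
Conditions: MsCl, Et3N, CH2Cl2, −20 → 0 °C; then DBU (1.1 equiv), 0 °C, 10 min
Reagents that add atoms: none
Why: Mesylation and E1cB elimination (aldol condensation) give the conjugated E enone.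

Step 18
Reactants: 22 bromo dienone
Product: 23 (6E)-trienone (C5 bears the C4=CH2 vinyl group)
Conditions: CH2=CHSnBu3, Pd(PPh3)4 (5 mol%), CuI (10 mol%), DMF, rt
Reagents that add atoms: tributyl(vinyl)stannane, C=C[Sn](CCCC)(CCCC)CCCC
Why: Stille coupling of the 2-bromodiene under neutral conditions; 23 is used at once because cross-conjugated trienes dimerise slowly.

Step 19
Reactants: 23 trienone
Product: 24 (6R,7S)-trans-6,7-epoxy ketone
Conditions: La(O-i-Pr)3, (R)-BINOL, Ph3As=O (1:1:1, 10 mol%), t-BuOOH, 4 Å MS, THF, rt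
Reagents that add atoms: tert-butyl hydroperoxide, CC(C)(C)OO
Why: Lanthanum–BINOL-catalysed asymmetric Weitz–Scheffer epoxidation: only the acyclic s-cis enone reacts (not the hindered ring enone or the diene), the E geometry gives the trans epoxide and the (R)-BINOL complex selects the face that gives 6R,7S.

Step 20
Reactants: 24 epoxy ketone
Product: 25 anti chlorohydrin (6-chloro-7-hydroxy-8-ketone, C6 and C7 as in target)
Conditions: LiCl, AcOH, THF, 0 °C → rt
Reagents that add atoms: lithium chloride, [Li+].[Cl-]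
Why: Regioselective SN2 epoxide opening at C6 (allylic and β to the ketone) with inversion sets C6; C7 is retained.

Step 21
Reactants: 25 chlorohydrin
Product: 26 7-O-(2-bromopropanoyl) ester
Conditions: 2-bromopropanoyl bromide, pyridine, CH2Cl2, −20 → 0 °C
Reagents that add atoms: 2-bromopropanoyl bromide, CC(Br)C(Br)=O
Why: Acylation of the only free hydroxyl under weakly basic conditions that do not re-close the epoxide.

Step 22
Reactants: 26 bromopropanoate
Product: 27 γ-lactone (C7, C8, C17 as in target; 2,9,11-tris-O-TES)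
Conditions: Zn dust (activated with Me3SiCl), THF, 0 °C → rt; aq. NH4Cl
Reagents that add atoms: none
Why: Intramolecular Reformatsky reaction: the zinc enolate adds to the C8 ketone on the face anti to the C6 substituent of C7 (C9 trans to C6), and the zinc-chelated transition state keeps CH3-18 away from C9, i.e. cis to the new hydroxyl.

Step 23
Reactants: 27 tris-TES lactone
Product: 28 seco-tetraol (2-, 8-, 9-, 11-OH)
Conditions: HF·pyridine, pyridine, THF, 0 °C → rt
Reagents that add atoms: none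
Why: Fluoride-mediated desilylation of all three TES ethers; the allylic chloride and the lactone are stable to buffered HF.

Step 24
Reactants: 28 seco-tetraol
Product: 29 (3Z)-cyclodecadiene tetraol
Conditions: second-generation Hoveyda–Grubbs catalyst (15 mol%), 1,4-benzoquinone (30 mol%), ClCH2CH2Cl (1 mM), 60 °C
Reagents that add atoms: none
Why: Ring-closing metathesis between the C3 vinyl group and the monosubstituted end of the diene releases ethene; under thermodynamic control the less strained cis (3Z) ten-membered alkene forms.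

Step 25
Reactants: 29 macrocyclic tetraol
Product: 30 3,4-epoxy tetraol (C3, C4 as in target)
Conditions: VO(acac)2 (5 mol%), t-BuOOH, CH2Cl2, 0 °C
Reagents that add atoms: tert-butyl hydroperoxide, CC(C)(C)OO
Why: Hydroxyl-directed (Sharpless–Michaelson) epoxidation of the Z allylic alcohol only; in the A(1,3)-minimised conformer the C2 hydroxyl delivers oxygen to give the threo cis-epoxy alcohol.

Step 26
Reactants: 30 epoxy tetraol
Product: 31 CNP0176724.2 (target)
Conditions: Ac2O, pyridine, DMAP (cat.), CH2Cl2, 0 °C → rt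
Reagents that add atoms: acetic anhydride, CC(=O)OC(C)=O
Why: Acetylation of the two secondary alcohols (C2, C9); the tertiary C8 and C11 hydroxyls do not react under these conditions.

**Compound list**
1 | but-3-en-2-one | CC(=O)C=C | starting material
2 | 2-(triisopropylsilyloxy)buta-1,3-diene | C=CC(=C)O[Si](C(C)C)(C(C)C)C(C)C | intermediate
3 | ethyl (E)-3-methyl-4-oxobut-2-enoate | CCOC(=O)/C=C(\C)C=O | starting material
4 | ethyl (1S,6S)-6-formyl-6-methyl-3-(triisopropylsilyloxy)cyclohex-3-ene-1-carboxylate | O=C[C@@]1(C)CC=C(O[Si](C(C)C)(C(C)C)C(C)C)C[C@@H]1C(=O)OCC | intermediate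
5 | ethyl (1S,6S)-6-[(1S)-1-hydroxyprop-2-enyl]-6-methyl-3-(triisopropylsilyloxy)cyclohex-3-ene-1-carboxylate | C=C[C@H](O)[C@@]1(C)CC=C(O[Si](C(C)C)(C(C)C)C(C)C)C[C@@H]1C(=O)OCC | intermediate
6 | 2-O-TES ether of 5 | C=C[C@H](O[Si](CC)(CC)CC)[C@@]1(C)CC=C(O[Si](C(C)C)(C(C)C)C(C)C)C[C@@H]1C(=O)OCC | intermediate
7 | C9 Weinreb amide | C=C[C@H](O[Si](CC)(CC)CC)[C@@]1(C)CC=C(O[Si](C(C)C)(C(C)C)C(C)C)C[C@@H]1C(=O)N(C)OC | intermediate
8 | C9 ynone | C=C[C@H](O[Si](CC)(CC)CC)[C@@]1(C)CC=C(O[Si](C(C)C)(C(C)C)C(C)C)C[C@@H]1C(=O)C#C[Si](C)(C)C | intermediate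
9 | (9S)-propargylic alcohol | C=C[C@H](O[Si](CC)(CC)CC)[C@@]1(C)CC=C(O[Si](C(C)C)(C(C)C)C(C)C)C[C@@H]1[C@H](O)C#C[Si](C)(C)C | intermediate
10 | 2,9-bis-O-TES ether | C=C[C@H](O[Si](CC)(CC)CC)[C@@]1(C)CC=C(O[Si](C(C)C)(C(C)C)C(C)C)C[C@@H]1[C@H](O[Si](CC)(CC)CC)C#C[Si](C)(C)C | intermediate
11 | cyclohexenone (C12 ketone, C13=C14) | C=C[C@H](O[Si](CC)(CC)CC)[C@@]1(C)C=CC(=O)C[C@@H]1[C@H](O[Si](CC)(CC)CC)C#C[Si](C)(C)C | intermediate
12 | 11-methyl enone (C11 epimers; major, methyl trans to C9, shown) | C=C[C@H](O[Si](CC)(CC)CC)[C@@]1(C)C=CC(=O)[C@@H](C)[C@@H]1[C@H](O[Si](CC)(CC)CC)C#C[Si](C)(C)C | intermediate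
13 | 11-hydroxy-11-methyl enone (C11 as in target) | C=C[C@H](O[Si](CC)(CC)CC)[C@@]1(C)C=CC(=O)[C@@](C)(O)[C@@H]1[C@H](O[Si](CC)(CC)CC)C#C[Si](C)(C)C | intermediate
14 | terminal alkyne (11-OH free) | C=C[C@H](O[Si](CC)(CC)CC)[C@@]1(C)C=CC(=O)[C@@](C)(O)[C@@H]1[C@H](O[Si](CC)(CC)CC)C#C | intermediate
15 | 2,9,11-tris-O-TES terminal alkyne | C=C[C@H](O[Si](CC)(CC)CC)[C@@]1(C)C=CC(=O)[C@@](C)(O[Si](CC)(CC)CC)[C@@H]1[C@H](O[Si](CC)(CC)CC)C#C | intermediate
16 | methyl ketone (C8 acetyl) | C=C[C@H](O[Si](CC)(CC)CC)[C@@]1(C)C=CC(=O)[C@@](C)(O[Si](CC)(CC)CC)[C@@H]1[C@H](O[Si](CC)(CC)CC)C(C)=O | intermediate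
17 | acrolein | C=CC=O | starting material
18 | 2,3-dibromopropanal (racemic, not isolated) | O=CC(Br)CBr | intermediate
19 | 2-bromoacrolein | C=C(Br)C=O | intermediate
20 | aldol adduct (6-hydroxy-8-ketone, C6 epimers) | C=C[C@H](O[Si](CC)(CC)CC)[C@@]1(C)C=CC(=O)[C@@](C)(O[Si](CC)(CC)CC)[C@@H]1[C@H](O[Si](CC)(CC)CC)C(=O)CC(O)C(Br)=C | intermediate
21 | C6 mesylate (C6 epimers, not isolated) | C=C[C@H](O[Si](CC)(CC)CC)[C@@]1(C)C=CC(=O)[C@@](C)(O[Si](CC)(CC)CC)[C@@H]1[C@H](O[Si](CC)(CC)CC)C(=O)CC(OS(C)(=O)=O)C(Br)=C | intermediate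
22 | (6E)-5-bromo dienone | C=C[C@H](O[Si](CC)(CC)CC)[C@@]1(C)C=CC(=O)[C@@](C)(O[Si](CC)(CC)CC)[C@@H]1[C@H](O[Si](CC)(CC)CC)C(=O)/C=C/C(Br)=C | intermediate
23 | (6E)-trienone | C=C[C@H](O[Si](CC)(CC)CC)[C@@]1(C)C=CC(=O)[C@@](C)(O[Si](CC)(CC)CC)[C@@H]1[C@H](O[Si](CC)(CC)CC)C(=O)/C=C/C(=C)C=C | intermediate
24 | (6R,7S)-trans-6,7-epoxy ketone | C=C[C@H](O[Si](CC)(CC)CC)[C@@]1(C)C=CC(=O)[C@@](C)(O[Si](CC)(CC)CC)[C@@H]1[C@H](O[Si](CC)(CC)CC)C(=O)[C@H]2O[C@@H]2C(=C)C=C | intermediate
25 | anti chlorohydrin (6-chloro-7-hydroxy-8-ketone) | C=C[C@H](O[Si](CC)(CC)CC)[C@@]1(C)C=CC(=O)[C@@](C)(O[Si](CC)(CC)CC)[C@@H]1[C@H](O[Si](CC)(CC)CC)C(=O)[C@@H](O)[C@@H](Cl)C(=C)C=C | intermediate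
26 | 7-O-(2-bromopropanoyl) ester (bromide centre racemic) | C=C[C@H](O[Si](CC)(CC)CC)[C@@]1(C)C=CC(=O)[C@@](C)(O[Si](CC)(CC)CC)[C@@H]1[C@H](O[Si](CC)(CC)CC)C(=O)[C@@H](OC(=O)C(C)Br)[C@@H](Cl)C(=C)C=C | intermediate
27 | γ-lactone, 2,9,11-tris-O-TES | C=C[C@H](O[Si](CC)(CC)CC)[C@@]1(C)C=CC(=O)[C@@](C)(O[Si](CC)(CC)CC)[C@@H]1[C@H](O[Si](CC)(CC)CC)[C@]2(O)[C@@H](C)C(=O)O[C@H]2[C@@H](Cl)C(=C)C=C | intermediate
28 | seco-tetraol | C=C[C@H](O)[C@@]1(C)C=CC(=O)[C@@](C)(O)[C@@H]1[C@H](O)[C@]2(O)[C@@H](C)C(=O)O[C@H]2[C@@H](Cl)C(=C)C=C | intermediate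
29 | (3Z)-cyclodecadiene tetraol | C=C1/C=C\[C@H](O)[C@@]2(C)C=CC(=O)[C@@](C)(O)[C@@H]2[C@H](O)[C@]2(O)[C@@H](C)C(=O)O[C@H]2[C@H]1Cl | intermediate
30 | 3,4-epoxy tetraol | C=C1[C@H]2O[C@H]2[C@H](O)[C@@]2(C)C=CC(=O)[C@@](C)(O)[C@@H]2[C@H](O)[C@]2(O)[C@@H](C)C(=O)O[C@H]2[C@H]1Cl | intermediate
31 | CNP0176724.2 | C=C1[C@H]2O[C@H]2[C@H](OC(C)=O)[C@@]2(C)C=CC(=O)[C@@](C)(O)[C@@H]2[C@H](OC(C)=O)[C@]2(O)[C@@H](C)C(=O)O[C@H]2[C@H]1Cl | target

**Totals**
Total step count: 26. Longest linear sequence: 25 steps (steps 1–14 and 16–26; step 15 is the side branch).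

**Three steps most likely to fail**

Step 24 (closure of the ten-membered ring). Medium-ring metathesis next to a quaternary carbon may stall or oligomerise, and the free allylic alcohol can be isomerised by ruthenium hydrides. Fallback: set out from 27 and close the ring before desilylation, so that the substrate has no free hydroxyl and the three bulky silyl ethers restrict the open-chain conformers (second-generation Grubbs catalyst, toluene, 0.5 mM, 80 °C), giving the tris-O-TES macrocycle F4. HF·pyridine then removes the silyl groups and the route is rejoined at 29.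

Step 22 (lactone annulation). The five-membered enolate cyclisation onto a hindered ketone is slow, and zinc may attack the allylic chloride. Fallback: set out from 25 and form the C8–C17 bond intermolecularly by a chelation-controlled Mukaiyama aldol with (E)-1-ethoxy-1-(trimethylsilyloxy)propene and MgBr2·OEt2 (CH2Cl2, −78 → −20 °C). The nucleophile adds to the magnesium chelate of O7 and the C8 carbonyl on the face away from C6, giving the β-hydroxy ethyl ester F3. Camphorsulfonic acid in toluene then closes the lactone onto O7 with loss of ethanol, and the route is rejoined at 27.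

Step 19 (asymmetric epoxidation of the trienone). The cross-conjugated triene is sensitive, and the bulky α′-silyloxy centre may slow or mis-direct the lanthanum catalyst. Fallback: set out from 23 and replace nucleophilic by hydroxyl-directed epoxidation. Luche reduction (NaBH4, CeCl3·7H2O, MeOH, −78 °C) of the less hindered acyclic enone, Felkin–Anh controlled by C9, gives the 8,9-syn allylic alcohol F1. Sharpless asymmetric epoxidation (Ti(O-i-Pr)4, D-(−)-diisopropyl tartrate, t-BuOOH, 4 Å MS, CH2Cl2, −20 °C; matched pairing, only the 6,7-alkene is allylic to a free hydroxyl) gives the erythro epoxy alcohol F2. Dess–Martin periodinane then returns the route to 24.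

Further compounds
F1 | step 19 | 8,9-syn allylic alcohol (C8 carbinol of 23) | C=C[C@H](O[Si](CC)(CC)CC)[C@@]1(C)C=CC(=O)[C@@](C)(O[Si](CC)(CC)CC)[C@@H]1[C@H](O[Si](CC)(CC)CC)[C@@H](O)/C=C/C(=C)C=C
F2 | step 19 | erythro 6,7-epoxy-8-ol | C=C[C@H](O[Si](CC)(CC)CC)[C@@]1(C)C=CC(=O)[C@@](C)(O[Si](CC)(CC)CC)[C@@H]1[C@H](O[Si](CC)(CC)CC)[C@@H](O)[C@H]2O[C@@H]2C(=C)C=C
F3 | step 22 | β-hydroxy ethyl ester (7,8-diol, C19 ethyl ester) | C=C[C@H](O[Si](CC)(CC)CC)[C@@]1(C)C=CC(=O)[C@@](C)(O[Si](CC)(CC)CC)[C@@H]1[C@H](O[Si](CC)(CC)CC)[C@](O)([C@@H](C)C(=O)OCC)[C@@H](O)[C@@H](Cl)C(=C)C=C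
F4 | step 24 | 2,9,11-tris-O-TES (3Z)-macrocycle | C=C1/C=C\[C@H](O[Si](CC)(CC)CC)[C@@]2(C)C=CC(=O)[C@@](C)(O[Si](CC)(CC)CC)[C@@H]2[C@H](O[Si](CC)(CC)CC)[C@]2(O)[C@@H](C)C(=O)O[C@H]2[C@H]1Cl
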